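Ring A of the flavone is a hydroquinone: the oxygens on C5 and C8 are para, C7 carries OMe and C6 carries H. These four carbons map onto methyl semisquarate, so ring A is disconnected at C8–C8a and C4a–C5, leaving a preformed 3-methoxy-2-aryl-4-pyranone (rings C and B). The key step is a thermal Moore ring expansion: a 4-hydroxy-3-methoxycyclobutenone attached to pyranone C6 opens to a dienylketene, which closes onto the pyranone C5=C6 bond and tautomerises, creating the C4a–C5 bond and the fully substituted ring A in one operation. The ring B triol is carried as benzyl ethers and released last by hydrogenolysis.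

Key step: step 10

Remark on the chemistry: the target is achiral; the carbinol centres created in the cyclobutenone intermediates are racemic and are lost before the end, so no stereocontrol is planned.

Step 1
Reactants: 1 3-hydroxy-4H-pyran-4-one (pyromeconic acid)
Product: 2 2-bromo-3-hydroxy-4H-pyran-4-one
Conditions: NBS, MeCN, 0 to 23 °C
Reagents that add atoms: N-bromosuccinimide, O=C1CCC(=O)N1Br
Why: Electrophilic bromination of the enol, whose C3 hydroxyl makes the ortho carbon C2 the nucleophilic site, the same position at which this pyranone is known to react with aldehydes.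

Step 2
Reactants: 2 2-bromo-3-hydroxy-4H-pyran-4-one
Product: 3 2-bromo-3-methoxy-4H-pyran-4-one
Conditions: MeI, K2CO3, acetone, 50 °C
Reagents that add atoms: iodomethane, CI
Why: Williamson O-methylation of the acidic enolic hydroxyl under mild carbonate conditions, which should leave the vinylic bromide untouched.

Step 3
Reactants: 4 5-bromo-1,2,3-trimethoxybenzene
Product: 5 5-bromobenzene-1,2,3-triol
Conditions: BBr3, CH2Cl2, −78 to 23 °C; then H2O
Reagents that add atoms: none
Why: Lewis acid ether cleavage with BBr3 removes all three aryl methyl groups while the aryl bromide is inert.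

Step 4
Reactants: 5 5-bromobenzene-1,2,3-triol
Product: 6 5-bromo-1,2,3-tris(benzyloxy)benzene
Conditions: BnBr, K2CO3, DMF, 60 °C, under N2
Reagents that add atoms: benzyl bromide, BrCc1ccccc1
Why: Threefold Williamson etherification of the phenols, run under nitrogen because the pyrogallol is oxidised by air in base.

Step 5
Reactants: 6 5-bromo-1,2,3-tris(benzyloxy)benzene
Product: 7 2-[3,4,5-tris(benzyloxy)phenyl]-4,4,5,5-tetramethyl-1,3,2-dioxaborolane
Conditions: B2pin2, Pd(dppf)Cl2 (cat.), KOAc, 1,4-dioxane, 90 °C
Reagents that add atoms: bis(pinacolato)diboron, CC1(C)OB(OC1(C)C)B1OC(C)(C)C(C)(C)O1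
Why: Miyaura borylation of an electron-rich aryl bromide, with the weak acetate base preventing onward biaryl coupling and sparing the benzyl ethers.

Step 6
Reactants: 3 2-bromo-3-methoxy-4H-pyran-4-one; 7 2-[3,4,5-tris(benzyloxy)phenyl]-4,4,5,5-tetramethyl-1,3,2-dioxaborolane
Product: 8 3-methoxy-2-[3,4,5-tris(benzyloxy)phenyl]-4H-pyran-4-one
Conditions: Pd(PPh3)4 (cat.), K2CO3, 1,4-dioxane/H2O, 85 °C
Reagents that add atoms: none
Why: Suzuki–Miyaura coupling, in which the C2–Br bond behaves as a vinylogous acyl bromide that should add quickly to zerovalent palladium, and the mild aqueous carbonate should leave the pyranone ring intact.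

Step 7
Reactants: 9 dimethyl squarate (3,4-dimethoxycyclobut-3-ene-1,2-dione)
Product: 10 racemic 4-hydroxy-2,3-dimethoxycyclobut-2-en-1-one
Conditions: LiAlH(OtBu)3, THF, −78 to −20 °C; aqueous work-up
Reagents that add atoms: none
Why: Mono 1,2-reduction of one squarate carbonyl by the hindered, mild hydride should stop at the alcohol because the remaining carbonyl is a deactivated vinylogous ester; the new carbinol centre is racemic and is removed in step 8.

Step 8
Reactants: 10 racemic 4-hydroxy-2,3-dimethoxycyclobut-2-en-1-one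
Product: 11 3-methoxycyclobut-3-ene-1,2-dione (methyl semisquarate)
Conditions: conc. HCl (cat.), CH2Cl2, 23 °C
Reagents that add atoms: none
Why: Acid-catalysed allylic transposition (ionisation of the C4 hydroxyl, capture of the released water at the methoxy-stabilised C2, loss of methanol) is the established way to alkyl semisquarates; 11 is used freshly prepared.

Step 9
Reactants: 8 3-methoxy-2-[3,4,5-tris(benzyloxy)phenyl]-4H-pyran-4-one; 11 3-methoxycyclobut-3-ene-1,2-dione
Product: 13 racemic 4-hydroxy-3-methoxy-4-{5-methoxy-4-oxo-6-[3,4,5-tris(benzyloxy)phenyl]-4H-pyran-2-yl}cyclobut-2-en-1-one, via 6-lithiopyranone 12 (not isolated)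
Conditions: TMPH, n-BuLi, THF, 0 °C; 8, −78 °C, 15 min; cannulate into 11 (1.2 equiv), THF, −78 °C; aq. NH4Cl
Reagents that add atoms: none
Why: Deprotonative lithiation with the hindered amide is expected at C6, the vinylic C–H next to the ring oxygen (as in chromones and 4-quinolones), and the alkenyllithium then undergoes 1,2-addition to the ketone carbonyl of 11 attached to the methoxy-bearing carbon, the other carbonyl being a deactivated vinylogous ester; the carbinol centre forms racemic and becomes sp2 in step 10.

Step 10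
Reactants: 13 racemic 4-hydroxy-3-methoxy-4-{5-methoxy-4-oxo-6-[3,4,5-tris(benzyloxy)phenyl]-4H-pyran-2-yl}cyclobut-2-en-1-one
Product: 16 5,8-dihydroxy-3,7-dimethoxy-2-[3,4,5-tris(benzyloxy)phenyl]-4H-chromen-4-one, via dienylketene 14 (not isolated), via bicyclic dienone 15 (not isolated)
Conditions: degassed toluene, 110 °C, argon
Reagents that add atoms: none
Why: Heating breaks the C1–C4 bond of the cyclobutenone in a conrotatory 4π electrocyclic ring opening in which the hydroxyl group, as the stronger donor, rotates outward, so the pyranonyl group sits cis to the ketene in dienylketene 14. A thermal disrotatory 6π electrocyclisation across the ketene C=C, the C(OMe)=C(OH) bond and the pyranone C5=C6 bond then joins the ketene carbon to pyranone C5, closing the six-membered carbocycle (ring A) as dienone 15, and a proton shift from C4a to the C5 oxygen gives the aromatic hydroquinone. The closest known reaction type is the Moore rearrangement of 4-alkenyl- and 4-(hetero)aryl-4-hydroxycyclobutenones to hydroquinones and quinones. No stereocentre survives: the racemic carbinol carbon of 13 becomes sp2 C8 and the C4a centre of 15 is erased on tautomerisation. The selectivity needed is regiochemical (OMe at C7 next to the C8 hydroxyl, H at C6) and is already fixed in 13, whose methoxy group sits on the carbon adjacent to the carbinol; closure can only take place at C5, the sole hydrogen-bearing neighbour of C6 and the nucleophilic α-carbon of the vinylogous ester. Degassed solvent should keep 16 in the hydroquinone state, and it is carried forward without chromatography.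

Step 11
Reactants: 16 5,8-dihydroxy-3,7-dimethoxy-2-[3,4,5-tris(benzyloxy)phenyl]-4H-chromen-4-one
Product: 17 5,8-dihydroxy-3,7-dimethoxy-2-(3,4,5-trihydroxyphenyl)-4H-chromen-4-one (5,8,3',4',5'-pentahydroxy-3,7-dimethoxyflavone)
Conditions: H2 (1 atm), Pd/C (palladium on carbon), THF/MeOH, 23 °C; filtration under argon
Reagents that add atoms: none
Why: Catalytic hydrogenolysis of the three aryl benzyl ethers, under which the tetrasubstituted, conjugated C2=C3 bond and the methyl ethers should survive and any 5,8-quinone formed by stray air is returned to the hydroquinone.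

Compound list
1 | 3-hydroxy-4H-pyran-4-one (pyromeconic acid) | O=c1ccocc1O | starting material
2 | 2-bromo-3-hydroxy-4H-pyran-4-one | O=c1ccoc(Br)c1O | intermediate
3 | 2-bromo-3-methoxy-4H-pyran-4-one | COc1c(Br)occc1=O | intermediate
4 | 5-bromo-1,2,3-trimethoxybenzene | COc1cc(Br)cc(OC)c1OC | starting material
5 | 5-bromobenzene-1,2,3-triol | Oc1cc(Br)cc(O)c1O | intermediate
6 | 5-bromo-1,2,3-tris(benzyloxy)benzene | Brc1cc(OCc2ccccc2)c(OCc2ccccc2)c(OCc2ccccc2)c1 | intermediate
7 | 2-[3,4,5-tris(benzyloxy)phenyl]-4,4,5,5-tetramethyl-1,3,2-dioxaborolane | CC1(C)OB(c2cc(OCc3ccccc3)c(OCc3ccccc3)c(OCc3ccccc3)c2)OC1(C)C | intermediate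
8 | 3-methoxy-2-[3,4,5-tris(benzyloxy)phenyl]-4H-pyran-4-one | COc1c(-c2cc(OCc3ccccc3)c(OCc3ccccc3)c(OCc3ccccc3)c2)occc1=O | intermediate
9 | dimethyl squarate (3,4-dimethoxycyclobut-3-ene-1,2-dione) | COC1=C(OC)C(=O)C1=O | starting material
10 | racemic 4-hydroxy-2,3-dimethoxycyclobut-2-en-1-one | COC1=C(OC)C(O)C1=O | intermediate
11 | 3-methoxycyclobut-3-ene-1,2-dione (methyl semisquarate) | COC1=CC(=O)C1=O | intermediate
12 | 6-lithio-3-methoxy-2-[3,4,5-tris(benzyloxy)phenyl]-4H-pyran-4-one | [Li]c1cc(=O)c(OC)c(-c2cc(OCc3ccccc3)c(OCc3ccccc3)c(OCc3ccccc3)c2)o1 | intermediate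
13 | racemic 4-hydroxy-3-methoxy-4-{5-methoxy-4-oxo-6-[3,4,5-tris(benzyloxy)phenyl]-4H-pyran-2-yl}cyclobut-2-en-1-one | COC1=CC(=O)C1(O)c1cc(=O)c(OC)c(-c2cc(OCc3ccccc3)c(OCc3ccccc3)c(OCc3ccccc3)c2)o1 | intermediate
14 | (Z)-4-hydroxy-3-methoxy-4-{5-methoxy-4-oxo-6-[3,4,5-tris(benzyloxy)phenyl]-4H-pyran-2-yl}buta-1,3-dien-1-one (dienylketene) | O=C=C/C(OC)=C(/O)c1cc(=O)c(OC)c(-c2cc(OCc3ccccc3)c(OCc3ccccc3)c(OCc3ccccc3)c2)o1 | intermediate
15 | racemic 8-hydroxy-3,7-dimethoxy-2-[3,4,5-tris(benzyloxy)phenyl]-4H-chromene-4,5(4aH)-dione | COC1=CC(=O)C2C(=O)C(OC)=C(c3cc(OCc4ccccc4)c(OCc4ccccc4)c(OCc4ccccc4)c3)OC2=C1O | intermediate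
16 | 5,8-dihydroxy-3,7-dimethoxy-2-[3,4,5-tris(benzyloxy)phenyl]-4H-chromen-4-one | COc1cc(O)c2c(=O)c(OC)c(-c3cc(OCc4ccccc4)c(OCc4ccccc4)c(OCc4ccccc4)c3)oc2c1O | intermediate
17 | 5,8,3',4',5'-pentahydroxy-3,7-dimethoxyflavone | COc1cc(O)c2c(=O)c(OC)c(-c3cc(O)c(O)c(O)c3)oc2c1O | target

Total step count: 11 steps.
Longest linear sequence: 7 steps (steps 3, 4, 5, 6, 9, 10, 11, from compound 4).

Steps most likely to fail

Step 9 (metalation and addition). Deprotonation may occur at C5 instead of C6 and be followed by ring fragmentation. The lithiated pyranone may add in conjugate fashion to unreacted 8 before it is trapped. The organolithium may attack the methoxy-bearing carbon of 11 with loss of methoxide. The fallback sets out from 8 and returns at 13. Zincation of 8 with the mild amide base TMPZnCl·LiCl (THF, 23 °C), a base class used to metalate 4-pyranones next to the ring oxygen without attack on the carbonyl, should give [5-methoxy-4-oxo-6-(3,4,5-tris(benzyloxy)phenyl)-4H-pyran-2-yl]zinc chloride F1. Quenching with I2 gives 6-iodo-3-methoxy-2-[3,4,5-tris(benzyloxy)phenyl]-4H-pyran-4-one F2. Iodine–magnesium exchange with iPrMgCl·LiCl (THF, −78 °C) then generates, with no amine or excess strong base present, [5-methoxy-4-oxo-6-(3,4,5-tris(benzyloxy)phenyl)-4H-pyran-2-yl]magnesium chloride F3, which is added to 11 at −78 °C and quenched with NH4Cl to give 13.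

Step 10 (ring expansion). The 6π closure onto the pyranone C5=C6 bond may be slow, so that the reversible ring opening drains through the hydroxyl-inward ketene and lactonises to a butenolide. The free hydroquinone may also oxidise and degrade during prolonged heating. The fallback sets out from 13 and returns at 16. The tertiary hydroxyl is capped (TESOTf, 2,6-lutidine, CH2Cl2, −78 °C) to give racemic 3-methoxy-4-{5-methoxy-4-oxo-6-[3,4,5-tris(benzyloxy)phenyl]-4H-pyran-2-yl}-4-(triethylsilyloxy)cyclobut-2-en-1-one F4. Thermolysis of this silyl ether (toluene, 110 °C) cannot lactonise and should deliver 5-hydroxy-3,7-dimethoxy-8-(triethylsilyloxy)-2-[3,4,5-tris(benzyloxy)phenyl]-4H-chromen-4-one F5, which cannot be oxidised to a quinone. HF·pyridine (THF, 0 °C) then removes the silyl group to give 16.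

Step 11 (global debenzylation). Cleavage of the hindered central benzyl ether may be incomplete. The pyranone C2=C3 bond may be slowly reduced on extended exposure. The hexa-oxygenated product may oxidise in air during filtration and purification. The fallback sets out from 16 and returns at 17. Non-reductive debenzylation with BCl3 and pentamethylbenzene as benzyl cation scavenger (CH2Cl2, −78 °C) gives crude 17. This is peracetylated at once (Ac2O, pyridine, DMAP) to 5,8-diacetoxy-3,7-dimethoxy-2-(3,4,5-triacetoxyphenyl)-4H-chromen-4-one F6, an air-stable compound that can be purified. Deacetylation with HCl in degassed MeOH under argon then releases 17.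

Further compounds
F1 | step 9 | [5-methoxy-4-oxo-6-(3,4,5-tris(benzyloxy)phenyl)-4H-pyran-2-yl]zinc chloride | Cl[Zn]c1cc(=O)c(OC)c(-c2cc(OCc3ccccc3)c(OCc3ccccc3)c(OCc3ccccc3)c2)o1
F2 | step 9 | 6-iodo-3-methoxy-2-[3,4,5-tris(benzyloxy)phenyl]-4H-pyran-4-one | COc1c(-c2cc(OCc3ccccc3)c(OCc3ccccc3)c(OCc3ccccc3)c2)oc(I)cc1=O
F3 | step 9 | [5-methoxy-4-oxo-6-(3,4,5-tris(benzyloxy)phenyl)-4H-pyran-2-yl]magnesium chloride | Cl[Mg]c1cc(=O)c(OC)c(-c2cc(OCc3ccccc3)c(OCc3ccccc3)c(OCc3ccccc3)c2)o1
F4 | step 10 | racemic 3-methoxy-4-{5-methoxy-4-oxo-6-[3,4,5-tris(benzyloxy)phenyl]-4H-pyran-2-yl}-4-(triethylsilyloxy)cyclobut-2-en-1-one | COC1=CC(=O)C1(O[Si](CC)(CC)CC)c1cc(=O)c(OC)c(-c2cc(OCc3ccccc3)c(OCc3ccccc3)c(OCc3ccccc3)c2)o1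
F5 | step 10 | 5-hydroxy-3,7-dimethoxy-8-(triethylsilyloxy)-2-[3,4,5-tris(benzyloxy)phenyl]-4H-chromen-4-one | COc1cc(O)c2c(=O)c(OC)c(-c3cc(OCc4ccccc4)c(OCc4ccccc4)c(OCc4ccccc4)c3)oc2c1O[Si](CC)(CC)CC
F6 | step 11 | 5,8-diacetoxy-3,7-dimethoxy-2-(3,4,5-triacetoxyphenyl)-4H-chromen-4-one | COc1cc(OC(C)=O)c2c(=O)c(OC)c(-c3cc(OC(C)=O)c(OC(C)=O)c(OC(C)=O)c3)oc2c1OC(C)=O
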